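At early times the west run reads 3.4% target and 0.4% side product after 5.00 h, and your question is how long that lead lasts.

| flask | starting material | reagent | free catalyst | temperature | remark | time |
|---|---|---|---|---|---|---|
| south-west | 0.0024 M | 1 equiv | 5 mol% | 25 °C | run made earlier |  |
| west | 0.0074 M | 1 equiv | 5 mol% | 40 °C | run made earlier |  |
| Monday's | 0.012 M | 1.00 equiv | 5 mol% |  | at 50 °C until 6.0 h, from then on at 30 °C | 20 h |
| Saturday's | 0.0040 M | 1.00 equiv | 5 mol% |  | at 50 °C throughout | 20 h |

- south-west (time / h: target / %, side product / %, starting material / %): 3.00: 0, 0, 100.9; 6.00: 1.3, 0, 100.0; 10.0: 0.7, 0, 99.0; 15.0: 0.8, 0.2, 99.0; 30.0: 2.0, 0.4, 96.4; 48.0: 4.9, 0.5, 94.2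
- west (time / h: target / %, side product / %, starting material / %): 1.50: 0.4, 0, 98.6; 3.00: 1.6, 0, 97.2; 5.00: 3.4, 0.4, 95.2; 8.00: 6.3, 0.2, 92.7; 12.0: 9.8, 1.5, 87.5; 25.0: 15.0, 8.7, 75.1

(each reading ± 0.5 percentage points)

- the numbers in the tables scatter with a standard deviation of 0.5 percentage points
- where the amount of starting material changes, what is given in equivalents or mol% on it follows

* the winner by share of target in all that became target or side product; "neither" if no more than 2 percentage points parts them (Monday's / Saturday's / neither)
* share of target in all that became target or side product, Monday's
* share of target in all that became target or side product, Saturday's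

Between 12.0 h and 25.0 h the west run used 12 percentage points of starting material and gained 7.2 points of side product, a reading of 0.581. Carry this number: the onward fraction, the points of side product gained per point of starting material used over the same hours. One rate is divided by the other, so time drops out. Above one, with the bound forms of the catalyst steady, target is shrinking.

Turn time first. By hand, a stretch at this fraction puts 41.9% of the starting material it uses into target, less than the west run's share of target, the selectivity, which reads 86.7% at 12.0 h, so that share should fall. In the west run it reads 63.3% at 25.0 h.

Turn temperature next. By hand, heat should bring that fall sooner, and the south-west run at 25 °C reads 90.7% at 48.0 h, higher than the west figure.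

Turn the amount last. The two runs changed it together with temperature, so they give you no separate reading, and Monday's stands at 0.012 M against 0.0040 M for Saturday's.

My own reckoning puts Saturday's, held at 50 °C, below the west run's 63.3%, and Monday's, cooled to 30 °C after 6.0 h, above it, with the amount left unpriced. The forecast names Monday's, with 70% (52% to 84%) for Monday's and 35% (20% to 68%) for Saturday's, holding that “high temperature and dilution favour side product”.

The flasks give 56.9% for Monday's and 56.5% for Saturday's, so the answer is neither.

    catalyst intermediate D ⇌ catalyst intermediate E (K = 0.630, k = 5.20 /h, Ea = 87.0 kJ/mol, ΔH = −43.0 kJ/mol)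
    starting material + catalyst intermediate C → catalyst intermediate D (k = 440 /M/h, Ea = 50.0 kJ/mol)
    catalyst intermediate B → catalyst intermediate C (k = 5.10 /h, Ea = 96.0 kJ/mol)
    target + released group → side product (k = 94.0 /M/h, Ea = 74.0 kJ/mol)
    reagent + free catalyst ⇌ catalyst intermediate A (K = 73.0 /M, k = 420 /M/h, Ea = 50.0 kJ/mol, ΔH = −14.0 kJ/mol)
    catalyst intermediate A → released group + catalyst intermediate B (k = 5.70 /h, Ea = 92.0 kJ/mol)
    crystals ⇌ released group, rate k7*(cs7 - [released group]) while solid is left; crystals form when [released group] > cs7 (solubility = 4.50 mM, k = 24.0 /h)
    catalyst intermediate E ⇌ free catalyst + target (K = 0.0190 M, k = 6.70 /h, Ea = 102 kJ/mol, ΔH = −90.0 kJ/mol)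
    (constants at 50 °C)

From 10.0 h to 20.0 h the onward fraction is 0.707 in Saturday's and 0.827 in cooled Monday's, each higher than the west reading of 0.581. The same flask as Saturday's, read on to 48.0 h, gives 1.07 for the hours from 20.0 h on, above one, and its share is 24.9%. In Saturday's at 8.89 h, starting material has a half-life of 37 h by its step with catalyst intermediate C into catalyst intermediate D, much longer than the 0.12 h of catalyst intermediate A by its step to released group and catalyst intermediate B. At 20.0 h Saturday's still holds 69.1% of its starting material.

All runs are calculated with constants of no real substance, noise included.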